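The six rings are called A–F, where A is the terminal 2,4,6-trihydroxyphenyl unit and F the 3,4,5-trihydroxyphenyl unit. Ring C is unique: it carries oxygen on C1 (ether to B), C3, C4, C5 (OH) and C6 (ether to D), and hydrogen only on C2. It is therefore assembled rather than functionalised. Dimethyl squarate supplies C3–C6 with their four oxygens, and a 1-(AB-aryloxy)vinyl anion supplies C1 and C2. The precursor is a racemic 4-(1-aryloxyvinyl)-2,3-dimethoxy-4-(methoxymethoxy)cyclobutenone. Heating it forms the C2–C3 bond and aromatises ring C in one operation. The crowded C1–O–B ether is already present, and the para oxygens emerge differentiated (C3 free OH, C6 MOM).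

Key step: step 8

Assumption: the target has no stereocentre and its diaryl ether bonds rotate freely, so stereochemistry appears only as transient alkene geometry and as a racemic quaternary carbon that is later planarised.

Step 1
Reactants: 1 4-bromo-2,6-dimethoxyphenol
Product: 2 2-(benzyloxy)-5-bromo-1,3-dimethoxybenzene
Conditions: BnBr, K2CO3, DMF, rt to 50 °C
Reagents that add atoms: benzyl bromide BrCc1ccccc1
Why: Williamson ether synthesis on an acidic phenol; the benzyl group masks the oxygen destined to bridge rings B and C and can later be removed without touching methyl or diaryl ethers.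

Step 2
Reactants: 2 2-(benzyloxy)-5-bromo-1,3-dimethoxybenzene, 3 2,4,6-trimethoxyphenol
Product: 4 2-(benzyloxy)-1,3-dimethoxy-5-(2,4,6-trimethoxyphenoxy)benzene (AB benzyl ether)
Conditions: CuI (10 mol %), picolinic acid (20 mol %), K3PO4, DMSO, 90 °C, Ar
Reagents that add atoms: none
Why: Ligand-accelerated Ullmann diaryl ether coupling, in which a phenoxide flanked by two methoxy groups is acceptable because the C–Br carbon of 2 has only hydrogen neighbours.

Step 3
Reactants: 4 AB benzyl ether
Product: 5 2,6-dimethoxy-4-(2,4,6-trimethoxyphenoxy)phenol (AB phenol)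
Conditions: H2 (1 atm), 10% Pd/C, EtOAc–MeOH, rt
Reagents that add atoms: none
Why: Catalytic hydrogenolysis cleaves only the benzylic C–O bond, and no halogen or other reducible group remains in 4.

Step 4
Reactants: 5 AB phenol, 6 trichloroethylene
Product: 8 2-{[(E)-1,2-dichloroethenyl]oxy}-1,3-dimethoxy-5-(2,4,6-trimethoxyphenoxy)benzene, via dichloroacetylene 7 (not isolated)
Conditions: K2CO3, DMF, 70 °C
Reagents that add atoms: none
Why: Elimination–addition vinylation: carbonate dehydrochlorinates 6 to the slim electrophile 7, to which even the hindered phenoxide adds in anti fashion, which sets the E geometry (lost again in the next step).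

Step 5
Reactants: 8 (E)-1,2-dichlorovinyl ether of the AB phenol
Product: 11 2-(ethynyloxy)-1,3-dimethoxy-5-(2,4,6-trimethoxyphenoxy)benzene, via chloroethynyl ether 9 (not isolated), via lithium aryloxyacetylide 10 (not isolated)
Conditions: n-BuLi (2.3 equiv), THF, −78 to −40 °C; H2O, −78 °C
Reagents that add atoms: none
Why: Dehydrochlorination followed by chlorine–lithium exchange is the established passage from 1,2-dichlorovinyl ethers to ynol ethers, the proton quench also repairs any stray ring lithiation, and the two ortho methoxy groups shield the sensitive aryloxyalkyne, which is carried on without storage.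

Step 6
Reactants: 11 AB ethynyl ether
Product: 12 tributyl{1-[2,6-dimethoxy-4-(2,4,6-trimethoxyphenoxy)phenoxy]ethenyl}stannane
Conditions: Bu3SnH (1.1 equiv), Pd(PPh3)4 (2 mol %), THF, 0 °C to rt
Reagents that add atoms: tributyltin hydride CCCC[SnH](CCCC)CCCC
Why: Palladium-catalysed syn hydrostannation of a terminal ynol ether, whose polarisation directs hydrogen to the terminal carbon and tin to the oxygen-bearing carbon, with any beta isomer removable on triethylamine-deactivated silica.

Step 7
Reactants: 12 alpha-stannylvinyl ether, 13 dimethyl squarate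
Product: 16 rac-4-{1-[2,6-dimethoxy-4-(2,4,6-trimethoxyphenoxy)phenoxy]ethenyl}-2,3-dimethoxy-4-(methoxymethoxy)cyclobut-2-en-1-one, via 1-aryloxyvinyllithium 14 (not isolated), via lithium alkoxide 15 (not isolated)
Conditions: n-BuLi (1.0 equiv), THF, −78 °C; cannulate into 13, THF, −78 °C; MOMCl, −78 to 0 °C
Reagents that add atoms: chloromethyl methyl ether COCCl
Why: Tin–lithium exchange gives the vinyl anion regiospecifically without touching the acidic ring C–H bonds, its 1,2-addition to one of the two equivalent carbonyl groups of 13 follows the usual organolithium–squarate pattern, and O-alkylation of the alkoxide by the very reactive MOMCl installs a base-stable, acid-labile donor group; the quaternary carbon arises as a racemate because nothing in the system is chiral, which is harmless since it becomes planar in the next step.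

Step 8
Reactants: 16 racemic 4-(1-aryloxyvinyl)-4-(methoxymethoxy)cyclobutenone
Product: 19 5-[2,6-dimethoxy-4-(2,4,6-trimethoxyphenoxy)phenoxy]-2,3-dimethoxy-4-(methoxymethoxy)phenol (ABC trimer; C3-OH free; C6-OMOM), via dienylketene 17 (not isolated), via cyclohexadienone 18 (not isolated)
Conditions: degassed p-xylene (0.01 M), 130 °C, Ar, base-washed glass
Reagents that add atoms: none
Why: Heat triggers conrotatory 4π opening of the bond between the carbonyl carbon and the quaternary carbon of 16, and the donor OMOM group turns outward so that the aryloxyvinyl group lies on the ketene side in the Z-configured dienylketene 17. The nucleophilic enol-ether CH2 then bonds to the electrophilic ketene carbon in a disrotatory 6π electrocyclisation (new bond C2–C3, six-membered ring C closed), and dienone 18 enolises irreversibly to phenol 19. This is the Moore-type thermal ring expansion of squarate-derived 4-alkenyl-4-alkoxycyclobutenones to hydroquinone monoethers, applied here to a vinyl group that carries an alpha-aryloxy substituent. No stereocentre is created, and the racemic quaternary carbon of 16 becomes the planar C6. Two selectivities are needed: the torquoselectivity, secured by the oxygen on the quaternary carbon, and the distinction of the para oxygens, secured because only the former ketene oxygen emerges as free OH (C3) while C6 keeps its MOM group. Dilute, degassed and acid-free conditions protect the ketene, the enol ether and the electron-rich phenol.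

Step 9
Reactants: 19 ABC trimer with free C3-OH
Product: 20 1-[2,6-dimethoxy-4-(2,4,6-trimethoxyphenoxy)phenoxy]-3,4,5-trimethoxy-2-(methoxymethoxy)benzene
Conditions: MeI, K2CO3, DMF, rt
Reagents that add atoms: iodomethane CI
Why: Williamson methylation of the only free phenol; the MOM acetal is inert to carbonate base, so C3 and C6 stay differentiated.

Step 10
Reactants: 20 ABC trimer with C6-OMOM
Product: 21 6-[2,6-dimethoxy-4-(2,4,6-trimethoxyphenoxy)phenoxy]-2,3,4-trimethoxyphenol (ABC phenol; C6-OH free)
Conditions: HCl (cat.), MeOH, 45 °C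
Reagents that add atoms: none
Why: Acid-catalysed acetal exchange removes the MOM group selectively, since aryl methyl ethers and diaryl ethers do not react with dilute methanolic HCl.

Step 11
Reactants: 22 5-iodo-1,2,3-trimethoxybenzene, 1 4-bromo-2,6-dimethoxyphenol
Product: 23 5-(4-bromo-2,6-dimethoxyphenoxy)-1,2,3-trimethoxybenzene (EF bromide)
Conditions: 22 (1.5 equiv), CuI (10 mol %), picolinic acid (20 mol %), K3PO4, DMSO, 80 °C, Ar
Reagents that add atoms: none
Why: Chemoselective Ullmann coupling: copper activates the C–I bond of 22 far faster than a C–Br bond, the bromide of 1 is further deactivated by its para phenoxide, and an excess of 22 keeps product 23 from reacting on.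

Step 12
Reactants: 23 EF bromide
Product: 24 5-(4-iodo-2,6-dimethoxyphenoxy)-1,2,3-trimethoxybenzene (EF iodide)
Conditions: NaI (2 equiv), CuI (5 mol %), trans-N,N'-dimethylcyclohexane-1,2-diamine (10 mol %), dioxane, 110 °C
Reagents that add atoms: sodium iodide [Na+].[I-]
Why: Copper-catalysed aromatic Finkelstein reaction, an equilibrium pulled to the iodide by precipitation of NaBr from dioxane, restores the halogen differentiation needed for the next coupling.

Step 13
Reactants: 24 EF iodide, 1 4-bromo-2,6-dimethoxyphenol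
Product: 25 5-[4-(4-bromo-2,6-dimethoxyphenoxy)-2,6-dimethoxyphenoxy]-1,2,3-trimethoxybenzene (DEF bromide)
Conditions: CuI (10 mol %), picolinic acid (20 mol %), K3PO4, DMSO, 80 °C, Ar
Reagents that add atoms: none
Why: Second iodide-selective Ullmann coupling of the same kind as step 11, run with near-equimolar partners and stopped when 24 is consumed so that the new C–Br bond survives.

Step 14
Reactants: 21 ABC phenol, 25 DEF bromide
Product: 26 pentadecamethyl ether of the target (rings A–F joined; every OH as OMe)
Conditions: CuI (20 mol %), picolinic acid (40 mol %), K3PO4, DMSO, 100 °C, Ar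
Reagents that add atoms: none
Why: Ullmann diaryl ether coupling with the same pairing as in steps 2, 11 and 13 (di-ortho-substituted phenoxide plus aryl halide without ortho substituents), with 21 as the only phenol and 25 as the only halide so that no chemoselectivity question arises.

Step 15
Reactants: 26 pentadecamethyl ether
Product: 27 target CNP0270681.0 (rings A–F; fifteen free OH)
Conditions: BBr3 (30 equiv), CH2Cl2, −78 °C to rt, Ar; MeOH quench, evaporate; Sephadex LH-20
Reagents that add atoms: none
Why: Lewis-acid ether cleavage: each methoxy oxygen binds BBr3 and bromide removes the methyl group by SN2 attack, a path closed to the five diaryl ether bridges, while exclusion of air and a volatile boron by-product allow the oxidisable polyphenol to be isolated without aqueous base.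

Compound list
1 | 4-bromo-2,6-dimethoxyphenol | COc1cc(Br)cc(OC)c1O | starting material
2 | 2-(benzyloxy)-5-bromo-1,3-dimethoxybenzene | COc1cc(Br)cc(OC)c1OCc1ccccc1 | intermediate
3 | 2,4,6-trimethoxyphenol | COc1cc(OC)c(O)c(OC)c1 | starting material
4 | 2-(benzyloxy)-1,3-dimethoxy-5-(2,4,6-trimethoxyphenoxy)benzene | COc1cc(OC)c(Oc2cc(OC)c(OCc3ccccc3)c(OC)c2)c(OC)c1 | intermediate
5 | 2,6-dimethoxy-4-(2,4,6-trimethoxyphenoxy)phenol | COc1cc(OC)c(Oc2cc(OC)c(O)c(OC)c2)c(OC)c1 | intermediate
6 | trichloroethylene | ClC=C(Cl)Cl | starting material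
7 | dichloroacetylene (formed in situ) | ClC#CCl | intermediate
8 | 2-{[(E)-1,2-dichloroethenyl]oxy}-1,3-dimethoxy-5-(2,4,6-trimethoxyphenoxy)benzene | Cl/C=C(/Cl)Oc1c(OC)cc(Oc2c(OC)cc(OC)cc2OC)cc1OC | intermediate
9 | 2-[(chloroethynyl)oxy]-1,3-dimethoxy-5-(2,4,6-trimethoxyphenoxy)benzene (formed in situ) | ClC#COc1c(OC)cc(Oc2c(OC)cc(OC)cc2OC)cc1OC | intermediate
10 | lithium acetylide of 11 (formed in situ) | [Li]C#COc1c(OC)cc(Oc2c(OC)cc(OC)cc2OC)cc1OC | intermediate
11 | 2-(ethynyloxy)-1,3-dimethoxy-5-(2,4,6-trimethoxyphenoxy)benzene | C#COc1c(OC)cc(Oc2c(OC)cc(OC)cc2OC)cc1OC | intermediate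
12 | tributyl{1-[2,6-dimethoxy-4-(2,4,6-trimethoxyphenoxy)phenoxy]ethenyl}stannane | C=C(Oc1c(OC)cc(Oc2c(OC)cc(OC)cc2OC)cc1OC)[Sn](CCCC)(CCCC)CCCC | intermediate
13 | dimethyl squarate | COC1=C(OC)C(=O)C1=O | starting material
14 | {1-[2,6-dimethoxy-4-(2,4,6-trimethoxyphenoxy)phenoxy]ethenyl}lithium (formed in situ) | [Li]C(=C)Oc1c(OC)cc(Oc2c(OC)cc(OC)cc2OC)cc1OC | intermediate
15 | racemic lithium alkoxide of the squarate 1,2-adduct (formed in situ) | C=C(Oc1c(OC)cc(Oc2c(OC)cc(OC)cc2OC)cc1OC)C1(O[Li])C(=O)C(OC)=C1OC | intermediate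
16 | rac-4-{1-[2,6-dimethoxy-4-(2,4,6-trimethoxyphenoxy)phenoxy]ethenyl}-2,3-dimethoxy-4-(methoxymethoxy)cyclobut-2-en-1-one | C=C(Oc1c(OC)cc(Oc2c(OC)cc(OC)cc2OC)cc1OC)C1(OCOC)C(=O)C(OC)=C1OC | intermediate
17 | (3Z)-5-(AB-aryloxy)-2,3-dimethoxy-4-(methoxymethoxy)hexa-1,3,5-trien-1-one (formed in situ) | O=C=C(OC)/C(OC)=C(OCOC)\C(=C)Oc1c(OC)cc(Oc2c(OC)cc(OC)cc2OC)cc1OC | intermediate
18 | 5-(AB-aryloxy)-2,3-dimethoxy-4-(methoxymethoxy)cyclohexa-2,4-dien-1-one (formed in situ) | O=C1CC(Oc2c(OC)cc(Oc3c(OC)cc(OC)cc3OC)cc2OC)=C(OCOC)C(OC)=C1OC | intermediate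
19 | 5-[2,6-dimethoxy-4-(2,4,6-trimethoxyphenoxy)phenoxy]-2,3-dimethoxy-4-(methoxymethoxy)phenol | Oc1cc(Oc2c(OC)cc(Oc3c(OC)cc(OC)cc3OC)cc2OC)c(OCOC)c(OC)c1OC | intermediate
20 | 1-[2,6-dimethoxy-4-(2,4,6-trimethoxyphenoxy)phenoxy]-3,4,5-trimethoxy-2-(methoxymethoxy)benzene | COc1cc(Oc2c(OC)cc(Oc3c(OC)cc(OC)cc3OC)cc2OC)c(OCOC)c(OC)c1OC | intermediate
21 | 6-[2,6-dimethoxy-4-(2,4,6-trimethoxyphenoxy)phenoxy]-2,3,4-trimethoxyphenol | COc1cc(Oc2c(OC)cc(Oc3c(OC)cc(OC)cc3OC)cc2OC)c(O)c(OC)c1OC | intermediate
22 | 5-iodo-1,2,3-trimethoxybenzene | COc1cc(I)cc(OC)c1OC | starting material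
23 | 5-(4-bromo-2,6-dimethoxyphenoxy)-1,2,3-trimethoxybenzene | COc1cc(Oc2c(OC)cc(Br)cc2OC)cc(OC)c1OC | intermediate
24 | 5-(4-iodo-2,6-dimethoxyphenoxy)-1,2,3-trimethoxybenzene | COc1cc(Oc2c(OC)cc(I)cc2OC)cc(OC)c1OC | intermediate
25 | 5-[4-(4-bromo-2,6-dimethoxyphenoxy)-2,6-dimethoxyphenoxy]-1,2,3-trimethoxybenzene | COc1cc(Oc2c(OC)cc(Oc3c(OC)cc(Br)cc3OC)cc2OC)cc(OC)c1OC | intermediate
26 | pentadecamethyl ether of the target | COc1cc(OC)c(Oc2cc(OC)c(Oc3cc(OC)c(OC)c(OC)c3Oc3cc(OC)c(Oc4cc(OC)c(Oc5cc(OC)c(OC)c(OC)c5)c(OC)c4)c(OC)c3)c(OC)c2)c(OC)c1 | intermediate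
27 | CNP0270681.0, hexameric phlorethol with rings A–F | Oc1cc(O)c(Oc2cc(O)c(Oc3cc(O)c(O)c(O)c3Oc3cc(O)c(Oc4cc(O)c(Oc5cc(O)c(O)c(O)c5)c(O)c4)c(O)c3)c(O)c2)c(O)c1 | target

Total step count: 15. Longest linear sequence: 12 (steps 1–10, 14, 15). The DEF branch (steps 11–13) joins at step 14.

Steps most likely to fail

1. Step 8.
- **What may go wrong:** The heat- and acid-sensitive enol ether and acetal groups may fragment before ring opening occurs. Alternatively, the crowded dienylketene may oligomerise before it folds into the conformation needed for closure.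
- **Fallback:** This replaces ring synthesis by classical arene functionalisation. It sets out from 5 and 22 and rejoins the route at 21. Rieche formylation of 22 (Cl2CHOMe, TiCl4, CH2Cl2, −78 to 0 °C) at one of its two equivalent free positions should give 6-iodo-2,3,4-trimethoxybenzaldehyde F1. Ullmann coupling of 5 with this ortho-formyl-activated iodide (CuI, picolinic acid, K3PO4, DMSO) should give the ABC aldehyde F2. Baeyer–Villiger oxidation (mCPBA, CH2Cl2) should turn it into the aryl formate F3, and methanolysis (K2CO3, MeOH) releases 21.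

2. Step 7.
- **What may go wrong:** The alpha-aryloxyvinyllithium may lose lithium aryloxide by carbenoid-type alpha-elimination, or it may abstract a ring proton flanked by two oxygens before it meets the squarate. The crowded tertiary lithium alkoxide may also be alkylated only sluggishly.
- **Fallback:** This uses a less basic magnesium nucleophile from a tin-free precursor, with protection as a separate operation. It sets out from 11 (with 13) and rejoins the route at 16. Markovnikov hydroiodination of 11 (NaI, TMSCl, H2O, MeCN, −20 °C) should give the 1-iodovinyl ether F4. Iodine–magnesium exchange (iPrMgCl·LiCl, THF, −40 °C) gives the vinylmagnesium chloride F5, which adds to 13. Work-up with NH4Cl delivers the isolated racemic tertiary alcohol F6, and MOMCl with iPr2NEt in CH2Cl2 converts it into 16.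

3. Step 14.
- **What may go wrong:** C–O bond formation may be slow between a phenoxide wedged between a methoxy and a bulky aryloxy group and a large electron-rich bromide. Loss of bromine from 25 and oxidative decay of the phenoxide could then compete.
- **Fallback:** This forms the hindered bond without metal and extends the chain stepwise. It sets out from 21 and rejoins the route at 26. Nucleophilic aromatic substitution of purchased 4-fluoro-2,6-dimethoxybenzaldehyde (O=Cc1c(OC)cc(F)cc1OC) by 21 (K2CO3, DMF, 120 °C) should give the ABCD aldehyde F7. Baeyer–Villiger oxidation (mCPBA) gives the formate F8, and methanolysis (K2CO3, MeOH) gives the ABCD phenol F9. F9 is an ordinary 2,6-dimethoxyphenol, and it is coupled with the EF iodide 24 under the conditions of step 13 to give 26.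

Further compounds
F1 | step 8 | 6-iodo-2,3,4-trimethoxybenzaldehyde | O=Cc1c(I)cc(OC)c(OC)c1OC
F2 | step 8 | 6-[2,6-dimethoxy-4-(2,4,6-trimethoxyphenoxy)phenoxy]-2,3,4-trimethoxybenzaldehyde | O=Cc1c(Oc2c(OC)cc(Oc3c(OC)cc(OC)cc3OC)cc2OC)cc(OC)c(OC)c1OC
F3 | step 8 | 6-[2,6-dimethoxy-4-(2,4,6-trimethoxyphenoxy)phenoxy]-2,3,4-trimethoxyphenyl formate | O=COc1c(Oc2c(OC)cc(Oc3c(OC)cc(OC)cc3OC)cc2OC)cc(OC)c(OC)c1OC
F4 | step 7 | 2-[(1-iodoethenyl)oxy]-1,3-dimethoxy-5-(2,4,6-trimethoxyphenoxy)benzene | C=C(I)Oc1c(OC)cc(Oc2c(OC)cc(OC)cc2OC)cc1OC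
F5 | step 7 | {1-[2,6-dimethoxy-4-(2,4,6-trimethoxyphenoxy)phenoxy]ethenyl}magnesium chloride | C=C([Mg]Cl)Oc1c(OC)cc(Oc2c(OC)cc(OC)cc2OC)cc1OC
F6 | step 7 | rac-4-{1-[2,6-dimethoxy-4-(2,4,6-trimethoxyphenoxy)phenoxy]ethenyl}-4-hydroxy-2,3-dimethoxycyclobut-2-en-1-one | C=C(Oc1c(OC)cc(Oc2c(OC)cc(OC)cc2OC)cc1OC)C1(O)C(=O)C(OC)=C1OC
F7 | step 14 | ABCD aldehyde, 2,6-dimethoxy-4-(ABC-aryloxy)benzaldehyde | O=Cc1c(OC)cc(Oc2c(Oc3c(OC)cc(Oc4c(OC)cc(OC)cc4OC)cc3OC)cc(OC)c(OC)c2OC)cc1OC
F8 | step 14 | ABCD formate, 2,6-dimethoxy-4-(ABC-aryloxy)phenyl formate | O=COc1c(OC)cc(Oc2c(Oc3c(OC)cc(Oc4c(OC)cc(OC)cc4OC)cc3OC)cc(OC)c(OC)c2OC)cc1OC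
F9 | step 14 | ABCD phenol, 2,6-dimethoxy-4-(ABC-aryloxy)phenol | Oc1c(OC)cc(Oc2c(Oc3c(OC)cc(Oc4c(OC)cc(OC)cc4OC)cc3OC)cc(OC)c(OC)c2OC)cc1OC
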